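## The problem

Germacrane numbering is used throughout. C1=C10 is the Z alkene, with methyl C14 on C10. C2–C3 is the ethano bridge. C4–C5 is the epoxide, with methyl C15 on C4. C6 carries OH, C7 isopropyl, C8 the 3,4,5-trimethoxybenzoate, and C9 is CH2.

1. The skeleton is a lone ten-membered carbocycle. End-to-end closure pays the full transannular and entropic price of a medium ring.
2. The ring holds two 1,5-related geometric elements of opposite sense: a Z trisubstituted alkene, and a trans trisubstituted epoxide that must come from an E alkene.
3. C4–C8 are five contiguous stereocentres. C7/C8 and C6/C7 are anti, O6/O8 are 1,3-syn, and the epoxide is threo to the C6 hydroxyl.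
4. C7 and C8 need an external source of chirality. C7 can then control C6 (Felkin–Anh), and the C6 hydroxyl can control C4 and C5 (directed epoxidation).
5. Two secondary oxygens flank C7 and only O8 is acylated, so C6 should remain a ketone until O8 carries its ester.
6. Fragile features are the epoxide next to a transannular alkene (acid), the β-oxy ketone stage (E1cB), the 1,5-diene (Cope rearrangement on heating) and the aryl ester (organometallic reagents).
7. The enabling feature is the run C10(C14)–C1–C2–C3–C4. Bonding C4 to C10 turns it into a cyclopentane with a methyl-bearing quaternary carbon between two oxygenated carbons, which is 2-methylcyclopentane-1,3-dione. The other five ring atoms, C5–C9, then form one side chain on C10 that ends in a methyl ketone whose CH3 is C5.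

## Retrosynthesis

**26 ⇒ 25 (both epoxide C–O bonds).** The epoxide goes in last because it is the most acid-sensitive group. The free C6 hydroxyl of 25 singles out C4=C5 over C1=C10. With H6 eclipsing the alkene to avoid the cis methyl C15, the hydroxyl sits on the outer face of the ring. Delivery of oxygen there gives the threo isomer.

**25 ⇒ 24 ⇒ 22 + 23 (C6–H, then O8–acyl).** Keeping C6 as the enone carbonyl while O8 is acylated makes the two oxygens chemically different without any protecting-group exchange. The forward reduction must be a 1,2-addition from the ring periphery.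

**22 ⇒ 21 ⇒ 20 ⇒ 18 (C4–C15).** The methyl C15 is cut from the β-carbon of the enone, which leads back to the ten-membered 1,3-diketone 18. The forward sequence is enol sulfonate formation followed by stereoretentive methyl coupling. It needs O4 rather than O6 to be sulfonylated, and it needs the chelated enolate geometry, in which C3 is trans to C6.

**18 ⇒ 14 (key step: C4–C5 formed, C4–C10 broken, C1=C10 formed).** Reconnecting C4 to C10 and opening C4–C5 shrinks the ten-membered ring to a cyclopentanone carrying a mesylate at C1 and a methyl ketone side chain. Cuts at C5–C6, C6–C7 or C1=C10 would each require direct closure of the ten-membered ring. Here only a seven-membered ring has to close, and the alkene geometry comes stereospecifically from a ring stereocentre. The price is that C15 is added afterwards.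

**14 ⇒ 13 ⇒ 12 ⇒ 10 + 5 (C7–C8).** The anti C7/C8 pair is the retron of an E-allylboronate addition. The vinyl group of the adduct is a latent acetyl group (C6, C5). This is the only step that needs an external source of chirality.

**10 ⇒ 8 ⇒ 7 ⇒ 6, and 5 ⇒ 3 ⇒ 1 + 2.** The allyl group of commercial dione 6 is C9 plus the latent C8 aldehyde. Monoreduction from the methyl face puts the hydroxyl cis to the side chain, which is the relation that encodes Z. Boronate 5 comes from an alkyne by hydroboration and one-carbon homologation.

## Roads not taken

**Alternative 1:** cut C5–C6, the most obvious choice. The forward key step is a Nozaki–Hiyama–Kishi closure (CrCl2, catalytic NiCl2) of iodo aldehyde A1. Both alkenes would be preset. However, the ten-membered ring must close head to tail at high dilution against the full ring strain, and the C6 configuration is left to an uncontrolled macrocyclic transition state. The chosen plan closes a seven-membered ring instead and sets C6 later on a defined enone.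

**Alternative 2:** cut C1=C10. The forward key step is ring-closing metathesis of diene A2 with the second-generation Grubbs catalyst. A trisubstituted alkene inside a ten-membered ring forms reluctantly and competes with dimerisation. Nothing in A2 fixes its geometry. O6 and O8 would also need orthogonal protection. In the chosen plan the Z geometry is a stereospecific consequence of one easily set ring stereocentre.

**Alternative 3:** cut C2–C3 and reconnect C5–C10. The forward key step is anionic oxy-Cope ring expansion of divinylcyclohexanol A3, with capture of the enolate.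
- On a cyclohexane made of C5–C10, O6, the isopropyl group and O8 are all cis.
- The chair that would give 1(10)Z,4E needs an axial isopropenyl at C5 and an axial methyl at C10.
- That chair puts either isopropyl and isopropenyl, or O6, O8 and C14, into 1,3-diaxial contact.
- The accessible chair leads to the wrong pair of geometries, and the extra oxygen at C5 must be removed afterwards.

Key step: step 9

Assumption: the catalyst enantiomers named in steps 3 and 6 are taken to give the configurations drawn; if the sense of induction is opposite, the other enantiomer of the catalyst is used.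

## Steps

Step 1
Reactants: 1 3-methylbut-1-yne; 2 pinacolborane
Product: 3 (E)-(3-methylbut-1-enyl)boronic acid pinacol ester
Conditions: Cp2ZrHCl (10 mol %), Et3N (10 mol %), neat, 60 °C
Reagents that add atoms: none
Why: Zirconocene-hydride-catalysed syn hydroboration of a terminal alkyne puts boron on the terminal carbon and should give only the E alkenylboronate.

Step 2
Reactants: 3 (E)-(3-methylbut-1-enyl)boronic acid pinacol ester
Product: 5 (E)-(4-methylpent-2-enyl)boronic acid pinacol ester, via lithium chloromethyl ate complex 4 (not isolated)
Conditions: BrCH2Cl, n-BuLi, THF, −78 °C to rt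
Reagents that add atoms: bromochloromethane, ClCBr
Why: Matteson homologation; LiCH2Cl adds to boron and the alkenyl group migrates with loss of chloride and retention of alkene geometry, giving the E allylboronate that the anti adduct requires.

Step 3
Reactants: 6 2-allyl-2-methylcyclopentane-1,3-dione
Product: 7 (2S,3S)-2-allyl-3-hydroxy-2-methylcyclopentanone (OH cis to allyl, trans to methyl)
Conditions: RuCl(p-cymene)[(S,S)-TsDPEN] (1 mol %), HCO2H/Et3N, CH2Cl2, 0 °C, stopped at monoreduction
Reagents that add atoms: none
Why: Desymmetrising asymmetric transfer hydrogenation of a 2,2-disubstituted 1,3-dione; hydride enters from the face of the small methyl group, so the hydroxyl ends cis to the allyl chain, the relation that later encodes the Z alkene. Both stereocentres are erased in step 9, so their absolute sense only serves to keep the intermediates single diastereomers.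

Step 4
Reactants: 7 (2S,3S)-2-allyl-3-hydroxy-2-methylcyclopentanone
Product: 8 mesylate of 7
Conditions: MsCl, Et3N, CH2Cl2, 0 °C
Reagents that add atoms: methanesulfonyl chloride, CS(=O)(=O)Cl
Why: Standard mesylation; the carbon between the ketone and the mesylate carbon is quaternary, so no β-elimination is possible, and the neopentyl-type sulfonate resists substitution.

Step 5
Reactants: 8 mesylate of 7
Product: 10 (2-mesyloxy-1-methyl-5-oxocyclopentyl)acetaldehyde with ring configuration as in 7, via secondary ozonide 9 (not isolated)
Conditions: O3, CH2Cl2, −78 °C; then Me2S, −78 °C to rt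
Reagents that add atoms: ozone, [O-][O+]=O
Why: Ozonolysis of the only alkene with reductive work-up uncovers C8 as an aldehyde; ketone and mesylate are inert.

Step 6
Reactants: 10 aldehyde; 5 (E)-(4-methylpent-2-enyl)boronic acid pinacol ester
Product: 12 anti homoallylic alcohol (C8 carbinol, C7 bearing isopropyl and vinyl, 7S,8R), via pinacol borate ester 11 (not isolated)
Conditions: (S)-TRIP phosphoric acid (5 mol %), toluene, −30 °C; neutral aqueous work-up
Reagents that add atoms: none
Why: Chiral-phosphoric-acid-catalysed allylboration through a closed Zimmerman–Traxler chair; the E boronate gives the anti C7/C8 pair and the catalyst chooses the aldehyde face. The hindered cyclopentanone does not compete.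

Step 7
Reactants: 12 anti homoallylic alcohol
Product: 13 TBS ether of 12
Conditions: TBSOTf, 2,6-lutidine, CH2Cl2, −78 to 0 °C
Reagents that add atoms: tert-butyldimethylsilyl triflate, CC(C)(C)[Si](C)(C)OS(=O)(=O)C(F)(F)F
Why: Silylation under non-nucleophilic, weakly basic conditions; it blocks O8 before it can add to the C4 ketone as a hemiketal and trigger a premature fragmentation.

Step 8
Reactants: 13 TBS ether of 12
Product: 14 methyl ketone (vinyl converted into acetyl, C6=O and C5H3)
Conditions: PdCl2 (10 mol %), CuCl, O2 (1 atm), DMF/H2O, rt
Reagents that add atoms: water, O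
Why: Tsuji–Wacker oxidation of a monosubstituted alkene gives the Markovnikov methyl ketone; no other alkene is present and the conditions are not basic enough to epimerise C7.

Step 9
Reactants: 14 methyl ketone
Product: 18 (1(10)Z,7R,8R)-8-(tert-butyldimethylsilyloxy)-15-norgermacr-1(10)-ene-4,6-dione, via potassium enolate 15 (not isolated), via bicyclic aldolate 16 (not isolated), via potassium diketonate 17 (not isolated)
Conditions: KHMDS (2.2 equiv, slow addition), THF (0.005 M), −40 to 0 °C; then AcOH
Reagents that add atoms: none
Why: Proposed new method: the kinetic enolate of the methyl ketone (C5) adds reversibly to the cyclopentanone carbonyl C4, closing a seven-membered ring in the 7-exo-trig (enolexo) mode, and the aldolate 16 is a 1,3-diol monosulfonate (O–C4–C10–C1–OMs) set up for Grob fragmentation. With the mesylate pseudo-equatorial, the shared C4–C10 bond is antiperiplanar to C1–O, so C4=O and C1=C10 form as mesylate leaves; the ten-membered ring is therefore never closed end to end but released by scission of the fusion bond. The closest known reaction types are the Wharton–Grob fragmentation of bicyclic 1,3-diol monosulfonates and the fragmentation of γ-sulfonyloxy ketones triggered by external hydride, alkoxide or organometallic nucleophiles; new here is an internal ketone enolate as the trigger. No permanent stereocentre is formed (C4 of 16 is transient); the new stereo-element is the alkene, and because C9 is cis to the mesylate on the cyclopentane it ends cis to C2, which is Z, while the epimeric mesylate would give E. The step needs reaction through the C5 enolate rather than the C3 or C7 enolates: these interconvert by proton transfer, their aldol adducts have no aligned leaving group and revert, and only 16 is drained irreversibly. Slow addition keeps the base limiting so that C4 is not masked as its own enolate. The second equivalent turns the acidic product into diketonate 17, which lowers the acidity of H7 and so guards C7 and the β-silyloxy group against epimerisation and E1cB loss.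

Step 10
Reactants: 18 ten-membered 1,3-diketone
Product: 20 4-trifluoromethanesulfonyloxy enone (C4=C5 with ring bonds C3 and C6 trans, triflate cis to the C6 carbonyl), via lithium diketonate 19 (not isolated)
Conditions: LiHMDS, THF, −78 °C; N-(5-chloro-2-pyridyl)bis(trifluoromethanesulfonimide), −78 to 0 °C; aq NH4Cl
Reagents that add atoms: N-(5-chloro-2-pyridyl)bis(trifluoromethanesulfonimide), FC(F)(F)S(=O)(=O)N(c1ccc(Cl)cn1)S(=O)(=O)C(F)(F)F
Why: Stereoselective enol sulfonate formation from a chelated 1,3-dicarbonyl enolate; lithium holds O4 and O6 syn, which places C3 trans to C6, the same extended C3–C7 arrangement as in the s-cis E enone that follows. The oxygen remote from the branched C7 (O4) should be sulfonylated.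

Step 11
Reactants: 20 enol triflate
Product: 21 (1(10)Z,4E,7R,8R)-8-(tert-butyldimethylsilyloxy)germacra-1(10),4-dien-6-one
Conditions: MeMgBr, Fe(acac)3 (5 mol %), THF/NMP, −30 °C
Reagents that add atoms: methylmagnesium bromide, C[Mg]Br
Why: Iron-catalysed cross-coupling of a β-dicarbonyl-derived enol triflate with a Grignard reagent is faster than carbonyl addition at this temperature and keeps the alkene geometry, so C15 enters cis to C6 (4E).

Step 12
Reactants: 21 silyloxy dienone
Product: 22 (1(10)Z,4E,7R,8R)-8-hydroxygermacra-1(10),4-dien-6-one
Conditions: HF·pyridine, pyridine, THF, 0 °C to rt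
Reagents that add atoms: none
Why: Buffered fluoride desilylation avoids both the base that would cause retro-aldol or E1cB reaction and the strong acid that would cyclise the 1,5-diene.

Step 13
Reactants: 22 hydroxy dienone; 23 3,4,5-trimethoxybenzoyl chloride
Product: 24 8-O-(3,4,5-trimethoxybenzoyl) dienone
Conditions: pyridine, DMAP (cat.), CH2Cl2, 0 °C
Reagents that add atoms: none
Why: Acylation of the only hydroxyl in the molecule; C6 is still a ketone, so no regiochemical question arises.

Step 14
Reactants: 24 ester dienone
Product: 25 allylic alcohol (6S by rule, same spatial arrangement as 6R in 26; 7S,8R)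
Conditions: NaBH4, CeCl3·7H2O, MeOH, −78 °C
Reagents that add atoms: none
Why: Luche 1,2-reduction leaves the ester and both alkenes untouched. The cis methyl C15 holds the enone s-cis, and the ring forces the C7–C8 bond perpendicular to the enone plane on the inner face with the isopropyl group gauche to the oxygen, so Felkin–Anh attack from the periphery should give the C6/C7 anti, O6/O8 syn alcohol.

Step 15
Reactants: 25 allylic alcohol
Product: 26 target, (1(10)Z,4S,5S,6R,7S,8R)-4,5-epoxy-6-hydroxygermacr-1(10)-en-8-yl 3,4,5-trimethoxybenzoate
Conditions: VO(acac)2 (5 mol %), t-BuOOH (decane), CH2Cl2, 0 °C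
Reagents that add atoms: tert-butyl hydroperoxide, CC(C)(C)OO
Why: Hydroxyl-directed epoxidation selects the allylic C4=C5 over the remote C1=C10. Allylic 1,3-strain with C15 puts H6 in the alkene plane and the hydroxyl on the outer face, so oxygen is delivered there, giving the trans epoxide threo to C6–OH under nearly neutral conditions.

## Compound list

1 | 3-methylbut-1-yne | CC(C)C#C | starting material
2 | pinacolborane | [H]B1OC(C)(C)C(C)(C)O1 | starting material
3 | (E)-(3-methylbut-1-enyl)boronic acid pinacol ester | CC(C)/C=C/B1OC(C)(C)C(C)(C)O1 | intermediate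
4 | lithium chloromethyl ate complex of 3 | [Li+].CC(C)/C=C/[B-]1(CCl)OC(C)(C)C(C)(C)O1 | intermediate
5 | (E)-(4-methylpent-2-enyl)boronic acid pinacol ester | CC(C)/C=C/CB1OC(C)(C)C(C)(C)O1 | intermediate
6 | 2-allyl-2-methylcyclopentane-1,3-dione | C=CCC1(C)C(=O)CCC1=O | starting material
7 | (2S,3S)-2-allyl-3-hydroxy-2-methylcyclopentanone | O=C1CC[C@H](O)[C@]1(C)CC=C | intermediate
8 | mesylate of 7 | O=C1CC[C@H](OS(C)(=O)=O)[C@]1(C)CC=C | intermediate
9 | secondary ozonide of 8 | O=C1CC[C@H](OS(C)(=O)=O)[C@]1(C)CC2OCOO2 | intermediate
10 | (2-mesyloxy-1-methyl-5-oxocyclopentyl)acetaldehyde | O=C1CC[C@H](OS(C)(=O)=O)[C@]1(C)CC=O | intermediate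
11 | pinacol borate ester of 12 | O=C1CC[C@H](OS(C)(=O)=O)[C@]1(C)C[C@@H](OB2OC(C)(C)C(C)(C)O2)[C@H](C=C)C(C)C | intermediate
12 | anti homoallylic alcohol (7S,8R) | O=C1CC[C@H](OS(C)(=O)=O)[C@]1(C)C[C@@H](O)[C@H](C=C)C(C)C | intermediate
13 | TBS ether of 12 | O=C1CC[C@H](OS(C)(=O)=O)[C@]1(C)C[C@@H](O[Si](C)(C)C(C)(C)C)[C@H](C=C)C(C)C | intermediate
14 | methyl ketone | O=C1CC[C@H](OS(C)(=O)=O)[C@]1(C)C[C@@H](O[Si](C)(C)C(C)(C)C)[C@H](C(C)=O)C(C)C | intermediate
15 | potassium enolate of 14 (C5) | [K+].O=C1CC[C@H](OS(C)(=O)=O)[C@]1(C)C[C@@H](O[Si](C)(C)C(C)(C)C)[C@H](C([O-])=C)C(C)C | intermediate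
16 | cis-fused bicyclo[5.3.0]decane aldolate | [K+].[O-][C@@]12CC[C@H](OS(C)(=O)=O)[C@]1(C)C[C@@H](O[Si](C)(C)C(C)(C)C)[C@@H](C(C)C)C(=O)C2 | intermediate
17 | potassium diketonate of 18 | [K+].CC(C)(C)[Si](C)(C)O[C@@H]1C/C(C)=C\CCC(=O)C=C([O-])[C@@H]1C(C)C | intermediate
18 | (1(10)Z,7R,8R)-8-(TBSO)-15-norgermacr-1(10)-ene-4,6-dione | CC(C)(C)[Si](C)(C)O[C@@H]1C/C(C)=C\CCC(=O)CC(=O)[C@@H]1C(C)C | intermediate
19 | chelated lithium diketonate of 18 | [Li+].CC(C)(C)[Si](C)(C)O[C@@H]1C/C(C)=C\CC/C([O-])=C/C(=O)[C@@H]1C(C)C | intermediate
20 | 4-triflyloxy enone (C3 trans to C6) | CC(C)(C)[Si](C)(C)O[C@@H]1C/C(C)=C\CC/C(OS(=O)(=O)C(F)(F)F)=C/C(=O)[C@@H]1C(C)C | intermediate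
21 | (1(10)Z,4E,7R,8R)-8-(TBSO)germacra-1(10),4-dien-6-one | CC(C)(C)[Si](C)(C)O[C@@H]1C/C(C)=C\CC/C(C)=C/C(=O)[C@@H]1C(C)C | intermediate
22 | (1(10)Z,4E,7R,8R)-8-hydroxygermacra-1(10),4-dien-6-one | O[C@@H]1C/C(C)=C\CC/C(C)=C/C(=O)[C@@H]1C(C)C | intermediate
23 | 3,4,5-trimethoxybenzoyl chloride | COc1cc(C(=O)Cl)cc(OC)c1OC | starting material
24 | 8-O-(3,4,5-trimethoxybenzoyl) dienone | COc1cc(C(=O)O[C@@H]2C/C(C)=C\CC/C(C)=C/C(=O)[C@@H]2C(C)C)cc(OC)c1OC | intermediate
25 | 6-hydroxy-8-O-(3,4,5-trimethoxybenzoyl) diene | COc1cc(C(=O)O[C@@H]2C/C(C)=C\CC/C(C)=C/[C@H](O)[C@@H]2C(C)C)cc(OC)c1OC | intermediate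
26 | target CNP0260213.11 | COc1cc(C(=O)O[C@@H]2C/C(C)=C\CC[C@]3(C)O[C@H]3[C@H](O)[C@@H]2C(C)C)cc(OC)c1OC | target

## Step count and least certain steps

Total step count: 15. Longest linear sequence: 13 (steps 3–15, from 6).

**Step 9 (key step, proposed new method).** Three things may go wrong. Closure of the seven-membered ring onto a ketone next to a quaternary carbon may be too unfavourable to feed the fragmentation. The product diketone may quench unreacted enolate by proton transfer. Slow enolisation at C7 may lead to loss of the silyloxy group. The fallback uses known chemistry and makes the enolate reductively rather than with base. It sets out from 14. Kinetic silyl enol ether formation and bromination with NBS give bromomethyl ketone F1. An intramolecular SmI2 Reformatsky reaction closes the ring to the bicyclic ketol F2. A classical Wharton–Grob fragmentation of this isolated 1,3-diol monomesylate with KOt-Bu returns to the route at 18.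

**Step 10.** Sulfonylation may go through a non-chelated enolate geometry, or at O6, because the ten-membered ring may not tolerate the extended chelate. The result would be loss of the E geometry or of the regiochemistry. The fallback installs C15 and the E alkene before ring closure and sets out from 13.
- LiAlH4 triggers a reductive Grob opening of the cyclopentanone to the acyclic Z alkenol F3.
- Oxidation and Seyferth–Gilbert homologation give terminal alkyne F4.
- Carboalumination (Me3Al, catalytic Cp2ZrCl2) and iodinolysis give E vinyl iodide F5.
- Selective dihydroxylation and periodate cleavage of the monosubstituted vinyl group give iodo aldehyde F6.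
- Nozaki–Hiyama–Kishi closure (CrCl2, catalytic NiCl2) gives macrocyclic allylic alcohol F7.
- Oxidation of F7 with Dess–Martin periodinane returns to the route at 21.

**Step 6.** Face selection on an unbranched aliphatic aldehyde may be incomplete, and the bulkier γ-isopropyl boronate may erode the anti selectivity. The fallback replaces allylation by an aldol reaction and sets out from 10. A boron-mediated anti aldol addition of S-tert-butyl 3-methylbutanethioate with a chiral menthone-derived dialkylbromoborane gives hydroxy thioester F8. Silylation gives F9, and Me2CuLi converts the thioester into the methyl ketone. This returns to the route at 14 and skips step 8.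

**Step 13.** The β-hydroxy ketone may undergo base-induced elimination, or transannular oxa-Michael addition of O8 to C4, faster than the hindered carbinol is acylated. The fallback removes the ketone first and sets out from 22. Narasaka–Prasad reduction (Et2BOMe, NaBH4) gives the syn diol F10. Monoacylation with 23 at low temperature at the less shielded O8 returns to the route at 25; O6 lies next to the alkene that carries the cis methyl.

**Step 14.** Facial selectivity may be poor if the enone reacts through a second ring conformer. The fallback accepts the wrong epimer and inverts it. It sets out from 24. The 6-epi alcohol F11 is subjected to a Mitsunobu reaction with chloroacetic acid to give the inverted chloroacetate F12. Thiourea removes the chloroacetyl group selectively in the presence of the aryl ester and returns to the route at 25.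

## Further compounds

F1 | step 9 | bromomethyl ketone | O=C1CC[C@H](OS(C)(=O)=O)[C@]1(C)C[C@@H](O[Si](C)(C)C(C)(C)C)[C@H](C(=O)CBr)C(C)C
F2 | step 9 | bicyclic ketol | O[C@@]12CC[C@H](OS(C)(=O)=O)[C@]1(C)C[C@@H](O[Si](C)(C)C(C)(C)C)[C@@H](C(C)C)C(=O)C2
F3 | step 10 | acyclic Z alkenol | OCCC/C=C(/C)C[C@@H](O[Si](C)(C)C(C)(C)C)[C@H](C=C)C(C)C
F4 | step 10 | terminal alkyne | C#CCC/C=C(/C)C[C@@H](O[Si](C)(C)C(C)(C)C)[C@H](C=C)C(C)C
F5 | step 10 | E vinyl iodide | I/C=C(\C)CC/C=C(/C)C[C@@H](O[Si](C)(C)C(C)(C)C)[C@H](C=C)C(C)C
F6 | step 10 | iodo aldehyde | I/C=C(\C)CC/C=C(/C)C[C@@H](O[Si](C)(C)C(C)(C)C)[C@H](C=O)C(C)C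
F7 | step 10 | macrocyclic allylic alcohol (C6 epimers) | CC(C)(C)[Si](C)(C)O[C@@H]1C/C(C)=C\CC/C(C)=C/C(O)[C@@H]1C(C)C
F8 | step 6 | anti hydroxy thioester | O=C1CC[C@H](OS(C)(=O)=O)[C@]1(C)C[C@@H](O)[C@H](C(=O)SC(C)(C)C)C(C)C
F9 | step 6 | silyloxy thioester | O=C1CC[C@H](OS(C)(=O)=O)[C@]1(C)C[C@@H](O[Si](C)(C)C(C)(C)C)[C@H](C(=O)SC(C)(C)C)C(C)C
F10 | step 13 | syn 6,8-diol | O[C@@H]1C/C(C)=C\CC/C(C)=C/[C@H](O)[C@@H]1C(C)C
F11 | step 14 | 6-epi alcohol | COc1cc(C(=O)O[C@@H]2C/C(C)=C\CC/C(C)=C/[C@@H](O)[C@@H]2C(C)C)cc(OC)c1OC
F12 | step 14 | inverted 6-chloroacetate | COc1cc(C(=O)O[C@@H]2C/C(C)=C\CC/C(C)=C/[C@H](OC(=O)CCl)[C@@H]2C(C)C)cc(OC)c1OC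
A1 | alternative 1 | iodo aldehyde bearing the final ester | COc1cc(C(=O)O[C@H](C/C(C)=C\CC/C(C)=C/I)[C@H](C=O)C(C)C)cc(OC)c1OC
A2 | alternative 2 | metathesis diene | C=C(C)C[C@@H](O[Si](C)(C)C(C)(C)C)[C@@H](C(C)C)[C@@H](O)/C=C(\C)CCC=C
A3 | alternative 3 | cis-divinylcyclohexanol | CC(C)(C)[Si](C)(C)O[C@@H]1C[C@@](C)(C=C)[C@@](O)(C(C)=C)[C@H](OCc2ccc(OC)cc2)[C@@H]1C(C)C
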